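**Retrosynthetic overview**
1. Target 25 ← desilylation of its 10-O-silyl ether 24 ← ring B by a two-carbon ring expansion (thermal 1,3-shift) of the vinylcyclobutane 23 (ring C-4/C-5/C-10/C-1), which is made in the same flask by a sensitized intramolecular [2+2] of the 3-vinylbutenolide (C-2=C-3–C-4=C-5) with the ring-C silyl enol ether (C-10=C-1) of 22.
2. Enabling feature: ring B is a cyclohex-3-enol (C-10–C-5–C-4=C-3–C-2–C-1). C-4 carries the lactone carbonyl and C-1 the furan, so the cyclobutane bond C-4–C-1 lies between an allyl/α-acyl radical site and a furfuryl radical site and should break near 90 °C.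
3. 22 ← enyne ring-closing metathesis (vinylbutenolide) ← ring C by a lateral (vinylogous) Dieckmann closure of a 2-methyl-3-furyl ketone onto a γ-lactone carbonyl (C-10), which also releases O-7.
4. The γ-lactone is the stereochemical template: (S)-5-(hydroxymethyl)furanone gives C-7, anti cuprate addition gives C-8, and double enolate alkylation anti to the C-8 methyl gives the C-9 quaternary centre.
5. Ring order: lactone template → furan attached → ring C → butenolide → ring A and cyclobutane → ring B.

Key step: step 15

Remark on locants: ring A = C-5, C-6, C-7 (OAc), C-8 (Me), C-9 (Me), C-10 (OH); ring B = C-10, C-1, C-2, C-3, C-4, C-5; lactone = C-4, C-18 (C=O), O, C-19, C-5; ring C = C-1, C-10, C-9, C-11, C-12 (C=O), C-13, C-16, with C-13 to C-16 and O forming the furan. The target is (1R,5S,7R,8S,9S,10R).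
Assumption: compounds 1, 3, 9, 12 and 19 are taken as commercial.

**Step 1**
Reactants: 1 2-bromoprop-2-en-1-ol
Product: 2 [(2-bromoprop-2-en-1-yl)oxy](tert-butyl)diphenylsilane
Conditions: TBDPSCl, imidazole, CH2Cl2, 0 °C to rt
Reagents that add atoms: tert-butyl(chloro)diphenylsilane CC(C)(C)[Si](Cl)(c1ccccc1)c1ccccc1
Why: Silyl ether formation at a primary allylic alcohol protects O-19 through the organometallic and enolate steps; no stereocentre is involved.

**Step 2**
Reactants: 3 (S)-5-(hydroxymethyl)furan-2(5H)-one
Product: 4 [(2S)-5-oxo-2,5-dihydrofuran-2-yl]methyl 4-methylbenzenesulfonate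
Conditions: TsCl, pyridine, CH2Cl2, 0 °C
Reagents that add atoms: 4-methylbenzenesulfonyl chloride Cc1ccc(cc1)S(Cl)(=O)=O
Why: Sulfonylation of the primary alcohol turns C-6 into an electrophile without touching the C-7 stereocentre taken from the chiral pool.

**Step 3**
Reactants: 4 the butenolide tosylate
Product: 5 [(2S,3S)-3-methyl-5-oxooxolan-2-yl]methyl 4-methylbenzenesulfonate (trans)
Conditions: Me2CuLi, Et2O, −78 °C; aq. NH4Cl
Reagents that add atoms: lithium dimethylcuprate [Li+].C[Cu-]C
Why: Cuprate 1,4-addition to the butenolide takes place anti to the C-7 substituent and sets C-8 trans to it, while the primary tosylate is not displaced at −78 °C.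

**Step 4**
Reactants: 5 the trans methyl lactone tosylate; 2 the bromoallyl silyl ether
Product: 7 (4S,5R)-5-{2-[(tert-butyldiphenylsilyloxy)methyl]prop-2-en-1-yl}-4-methyloxolan-2-one, via lithium dialkenylcuprate 6 (not isolated)
Conditions: 2, t-BuLi, Et2O, −78 °C; CuI, −40 °C; then 5, THF, −40 to −10 °C
Reagents that add atoms: none
Why: Substitution of a primary tosylate by a lithium dialkenylcuprate forms the C-5–C-6 bond; the lactone carbonyl is inert to the cuprate at low temperature and no stereocentre is touched.

**Step 5**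
Reactants: 7 the alkenyl lactone
Product: 8 (3S,4S,5R)-5-{2-[(tert-butyldiphenylsilyloxy)methyl]prop-2-en-1-yl}-3,4-dimethyloxolan-2-one (3,4-trans isomer expected to predominate)
Conditions: LDA, THF, −78 °C; MeI
Reagents that add atoms: iodomethane CI
Why: Lactone enolate methylation introduces C-20; its configuration is irrelevant because C-9 becomes an enolate again in step 6.

**Step 6**
Reactants: 8 the dimethyl lactone; 9 prop-2-en-1-yl bromoacetate
Product: 10 prop-2-en-1-yl [(3S,4S,5R)-5-{2-[(tert-butyldiphenylsilyloxy)methyl]prop-2-en-1-yl}-3,4-dimethyl-2-oxooxolan-3-yl]acetate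
Conditions: LDA, THF/DMPU, −78 to −40 °C; then 9
Reagents that add atoms: none
Why: Alkylation of the tetrasubstituted lactone enolate occurs anti to the methyl group on the adjacent carbon C-8 (1,2-induction), so C-11 enters trans to the C-8 methyl and the C-9 quaternary centre is set with both methyl groups cis.

**Step 7**
Reactants: 10 the allyl ester
Product: 11 [(3S,4S,5R)-5-{2-[(tert-butyldiphenylsilyloxy)methyl]prop-2-en-1-yl}-3,4-dimethyl-2-oxooxolan-3-yl]acetic acid
Conditions: Pd(PPh3)4 (5 mol %), morpholine, THF, rt; dilute acid work-up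
Reagents that add atoms: none
Why: Tsuji–Trost deallylation frees the C-12 acid under neutral conditions that spare the lactone, the silyl ether and the 1,1-disubstituted alkene.

**Step 8**
Reactants: 11 the lactone acid; 12 3-bromo-2-methylfuran
Product: 15 (3S,4S,5R)-5-{2-[(tert-butyldiphenylsilyloxy)methyl]prop-2-en-1-yl}-3,4-dimethyl-3-[2-(2-methylfuran-3-yl)-2-oxoethyl]oxolan-2-one, via acid chloride 13 (not isolated), via furylzinc chloride 14 (not isolated)
Conditions: 11, 1-chloro-N,N,2-trimethylprop-1-en-1-amine, CH2Cl2, 0 °C; 12, n-BuLi, THF, −78 °C, then ZnCl2; combine, Pd(PPh3)4 (5 mol %), THF, 0 °C to rt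
Reagents that add atoms: none
Why: Negishi acylation of the acid chloride (made without HCl) with the 3-furylzinc reagent gives the C-12 ketone chemoselectively in the presence of the lactone; no stereocentre is touched.

**Step 9**
Reactants: 15 the furyl ketone lactone
Product: 16 (6S)-6-[(2S,3R)-5-{[(tert-butyldiphenylsilyl)oxy]methyl}-3-hydroxyhex-5-en-2-yl]-6-methyl-5,6-dihydro-4H-cyclohepta[b]furan-4,7(8H)-dione
Conditions: t-BuOK (3 equiv), THF/t-BuOH 10:1, 0 to 40 °C; aq. NH4Cl
Reagents that add atoms: none
Why: Under equilibrating alkoxide conditions the C-11 enolate cannot close a ring, whereas the lateral dienolate (furan 2-methyl deprotonated, vinylogous to the C-12 ketone) attacks the lactone carbonyl C-10 in a seven-membered vinylogous Dieckmann condensation that expels the C-7 alkoxide and is pulled forward by deprotonation of the product at C-1; no stereocentre is touched.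

**Step 10**
Reactants: 16 the ring-C diketone alcohol
Product: 17 (2S,3R)-5-{[(tert-butyldiphenylsilyl)oxy]methyl}-2-[(6S)-6-methyl-4,7-dioxo-5,6,7,8-tetrahydro-4H-cyclohepta[b]furan-6-yl]hex-5-en-3-yl acetate
Conditions: Ac2O, pyridine, DMAP (cat.), CH2Cl2, 0 °C to rt
Reagents that add atoms: acetic anhydride CC(=O)OC(C)=O
Why: Acylation of the secondary C-7 alcohol installs the acetate of the target with retention, since the C–O bond is not broken.

**Step 11**
Reactants: 17 the acetate silyl ether
Product: 18 (2S,3R)-5-(hydroxymethyl)-2-[(6S)-6-methyl-4,7-dioxo-5,6,7,8-tetrahydro-4H-cyclohepta[b]furan-6-yl]hex-5-en-3-yl acetate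
Conditions: HF·pyridine, THF/pyridine, 0 °C to rt
Reagents that add atoms: none
Why: Buffered fluoride cleaves the primary silyl ether and leaves the acetate, the furan and the enolisable diketone unchanged.

**Step 12**
Reactants: 18 the allylic alcohol; 19 prop-2-ynoic acid
Product: 20 (4R,5S)-4-acetoxy-2-methylidene-5-[(6S)-6-methyl-4,7-dioxo-5,6,7,8-tetrahydro-4H-cyclohepta[b]furan-6-yl]hexyl prop-2-ynoate
Conditions: DCC, DMAP (5 mol %), CH2Cl2, −20 to 0 °C
Reagents that add atoms: none
Why: Steglich esterification at low temperature gives the propiolate (C-18, C-4, C-3) on O-19 without conjugate addition to the ynoate.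

**Step 13**
Reactants: 20 the enyne ester
Product: 21 (2R,3S)-1-(4-ethenyl-5-oxo-2,5-dihydrofuran-3-yl)-3-[(6S)-6-methyl-4,7-dioxo-5,6,7,8-tetrahydro-4H-cyclohepta[b]furan-6-yl]butan-2-yl acetate
Conditions: second-generation Grubbs catalyst RuCl2(=CHPh)(PCy3)(H2IMes) (10 mol %), ethylene (1 atm), toluene, 80 °C
Reagents that add atoms: none
Why: Exo-mode ring-closing enyne metathesis, precedented for alkynoate esters with N-heterocyclic-carbene ruthenium catalysts, joins C-4 to C-5 in the five-membered lactone and transfers the alkene methylene to C-3 as C-2, giving the 3-vinylbutenolide diene.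

**Step 14**
Reactants: 21 the vinylbutenolide diketone
Product: 22 the C-10 triethylsilyl enol ether of 21 (C-10=C-1 in ring C)
Conditions: TESOTf (1.1 equiv), Et3N, CH2Cl2, −78 °C
Reagents that add atoms: triethylsilyl trifluoromethanesulfonate CC[Si](CC)(CC)OS(=O)(=O)C(F)(F)F
Why: Soft enolisation silylates the most basic carbonyl (C-10) and removes the doubly activated C-1 proton (α to C-10, furfurylic, vinylogous to C-12), so the enol ether forms only toward C-1 (C-9 is quaternary) and faster than silylation of the butenolide.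

**Step 15**
Reactants: 22 the silyl enol ether / vinylbutenolide
Product: 24 10-O-triethylsilyl ether of target 25, via vinylcyclobutane 23 (not isolated)
Conditions: [Ir(dF(CF3)ppy)2(dtbbpy)]PF6 (2 mol %), 450 nm LEDs, degassed PhCF3, 25 °C; then 90 °C in the same flask with the light on
Reagents that add atoms: none
Why: Proposed new method: triplet energy transfer to the dienyl chromophore of 22 (closest known reaction types: the sensitized intramolecular [2+2] photocycloaddition of 1,3-dienes with alkenes, followed in the same flask by the thermal vinylcyclobutane-to-cyclohexene 1,3-shift) lets the C-5 terminus add 6-exo-trig to the enol ether carbon C-10, closing ring A and leaving a 1,4-diradical that is allyl/α-acyl stabilised at C-4 and furfuryl stabilised at C-1, which after intersystem crossing recombines C-4/C-1 to the cyclobutane 23. At 90 °C the strained, doubly stabilised C-4–C-1 bond homolyses again and C-1 recombines with the allyl terminus C-2, a formal 1,3-sigmatropic shift that enlarges the four-membered ring by two carbons to the strain-free cyclohexene ring B with C-3=C-4 conjugated to the lactone. C-10 is controlled by the C-9 quaternary centre, because the four-atom arm C-8 to C-5 reaches only the face of the ring-C enol ether on which C-8 stands (cis A/C fusion, O-10 cis to the C-9 methyl); C-5 follows because C-4 must bond to C-1 on the side of the new C-5–C-10 bond (cis-fused cyclobutane); C-1 is set by least-motion recombination on the face of ring C that carries C-5 (cis B/C fusion, retention at C-1). The step needs straight and not crossed regiochemistry and ring closure and not loss to cycloreversion: the 6-exo mode that produces the more stabilised furfuryl radical should secure the first, and cycloreversion only regenerates 22, which re-enters the photocycle, whereas ring B once formed has no low-energy chromophore and no weak bond. A thermal Diels–Alder reaction of 22 is not expected to compete, since it would have to join two fully substituted carbons next to the C-9 quaternary centre with mismatched polarity.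

**Step 16**
Reactants: 24 the tertiary silyl ether
Product: 25 target CNP0329797.1, (1R,5S,7R,8S,9S,10R)
Conditions: HF·pyridine, THF, 0 °C to rt
Reagents that add atoms: none
Why: Fluoride cleavage of the tertiary triethylsilyl ether under mildly acidic conditions should leave the C-7 acetate, the unsaturated lactone and the acylfuran untouched.

**Compound list**
1 | 2-bromoprop-2-en-1-ol | C=C(Br)CO | starting material
2 | [(2-bromoprop-2-en-1-yl)oxy](tert-butyl)diphenylsilane | C=C(Br)CO[Si](c1ccccc1)(c1ccccc1)C(C)(C)C | intermediate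
3 | (S)-5-(hydroxymethyl)furan-2(5H)-one | O=C1C=C[C@@H](CO)O1 | starting material
4 | [(2S)-5-oxo-2,5-dihydrofuran-2-yl]methyl 4-methylbenzenesulfonate | O=C1C=C[C@@H](COS(=O)(=O)c2ccc(C)cc2)O1 | intermediate
5 | [(2S,3S)-3-methyl-5-oxooxolan-2-yl]methyl 4-methylbenzenesulfonate | O=C1C[C@H](C)[C@@H](COS(=O)(=O)c2ccc(C)cc2)O1 | intermediate
6 | lithium bis{3-[(tert-butyldiphenylsilyl)oxy]prop-1-en-2-yl}cuprate (not isolated) | [Li+].C=C(CO[Si](c1ccccc1)(c1ccccc1)C(C)(C)C)[Cu-]C(=C)CO[Si](c1ccccc1)(c1ccccc1)C(C)(C)C | intermediate
7 | (4S,5R)-5-{2-[(tert-butyldiphenylsilyloxy)methyl]prop-2-en-1-yl}-4-methyloxolan-2-one | O=C1C[C@H](C)[C@@H](CC(=C)CO[Si](c2ccccc2)(c2ccccc2)C(C)(C)C)O1 | intermediate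
8 | (3S,4S,5R)-5-{2-[(tert-butyldiphenylsilyloxy)methyl]prop-2-en-1-yl}-3,4-dimethyloxolan-2-one | O=C1[C@@H](C)[C@H](C)[C@@H](CC(=C)CO[Si](c2ccccc2)(c2ccccc2)C(C)(C)C)O1 | intermediate
9 | prop-2-en-1-yl bromoacetate | C=CCOC(=O)CBr | starting material
10 | allyl ester of the C-9 quaternary lactone acid, (3S,4S,5R) | O=C1[C@@](C)(CC(=O)OCC=C)[C@H](C)[C@@H](CC(=C)CO[Si](c2ccccc2)(c2ccccc2)C(C)(C)C)O1 | intermediate
11 | C-9 quaternary lactone acetic acid, (3S,4S,5R) | O=C1[C@@](C)(CC(=O)O)[C@H](C)[C@@H](CC(=C)CO[Si](c2ccccc2)(c2ccccc2)C(C)(C)C)O1 | intermediate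
12 | 3-bromo-2-methylfuran | Cc1occc1Br | starting material
13 | acid chloride of 11 (not isolated) | O=C1[C@@](C)(CC(=O)Cl)[C@H](C)[C@@H](CC(=C)CO[Si](c2ccccc2)(c2ccccc2)C(C)(C)C)O1 | intermediate
14 | chloro(2-methylfuran-3-yl)zinc (not isolated) | Cc1occc1[Zn]Cl | intermediate
15 | 2-methylfuran-3-yl ketone lactone, (3S,4S,5R) | O=C1[C@@](C)(CC(=O)c2ccoc2C)[C@H](C)[C@@H](CC(=C)CO[Si](c3ccccc3)(c3ccccc3)C(C)(C)C)O1 | intermediate
16 | ring-C diketone with free C-7 hydroxyl, (7R,8S,9S) | O=C1Cc2occc2C(=O)C[C@@]1(C)[C@H](C)[C@H](O)CC(=C)CO[Si](c3ccccc3)(c3ccccc3)C(C)(C)C | intermediate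
17 | C-7 acetate of 16 | O=C1Cc2occc2C(=O)C[C@@]1(C)[C@H](C)[C@H](OC(C)=O)CC(=C)CO[Si](c3ccccc3)(c3ccccc3)C(C)(C)C | intermediate
18 | C-19 primary allylic alcohol (desilylated 17) | O=C1Cc2occc2C(=O)C[C@@]1(C)[C@H](C)[C@H](OC(C)=O)CC(=C)CO | intermediate
19 | prop-2-ynoic acid | OC(=O)C#C | starting material
20 | prop-2-ynoate ester of 18 | O=C1Cc2occc2C(=O)C[C@@]1(C)[C@H](C)[C@H](OC(C)=O)CC(=C)COC(=O)C#C | intermediate
21 | 3-vinylbutenolide diketone | O=C1Cc2occc2C(=O)C[C@@]1(C)[C@H](C)[C@H](OC(C)=O)CC3=C(C=C)C(=O)OC3 | intermediate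
22 | C-10 triethylsilyl enol ether of 21 | CC[Si](CC)(CC)OC1=Cc2occc2C(=O)C[C@@]1(C)[C@H](C)[C@H](OC(C)=O)CC3=C(C=C)C(=O)OC3 | intermediate
23 | vinylcyclobutane (C-4/C-5/C-10/C-1 ring cis-fused to ring A, ring C and the lactone; vinyl on C-4; not isolated) | CC(=O)O[C@@H]1C[C@@]23COC(=O)[C@]2(C=C)[C@H]4c5occc5C(=O)C[C@@](C)([C@@H]1C)[C@@]34O[Si](CC)(CC)CC | intermediate
24 | 10-O-triethylsilyl ether of the target | CC(=O)O[C@@H]1C[C@@]23COC(=O)C2=CC[C@H]2c4occc4C(=O)C[C@@](C)([C@@H]1C)[C@]23O[Si](CC)(CC)CC | intermediate
25 | CNP0329797.1, (1R,5S,7R,8S,9S,10R) | CC(=O)O[C@@H]1C[C@@]23COC(=O)C2=CC[C@H]2c4occc4C(=O)C[C@@](C)([C@@H]1C)[C@]23O | target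

**Step count**
Total steps: 16. Longest linear sequence: 15 steps (3 to 25, steps 2 to 16).

**Steps most likely to fail**

Step 15 (proposed new method). What may go wrong: the triplet 1,4-diradical may revert faster than it closes, the excited sensitizer may oxidise the silyl dienol ether instead of transferring energy, or hydrogen transfer within the thermally regenerated diradical may compete with C-1/C-2 recombination. The fallback sets out from 21 and comes back at 23. It removes the diene so that the classical enone–silyl enol ether [2+2] can be used, and regenerates the vinyl group thermally on the cyclobutane. Dihydroxylation of the terminal vinyl group of 21 (OsO4 cat., NMO; the electron-poor tetrasubstituted butenolide alkene and the acylfuran should react more slowly) gives the side-chain diol F1. Excess TESOTf/Et3N silylates both hydroxyls and forms the C-10 enol ether, giving the tris(triethylsilyl) compound F2. Irradiation at 350 nm through Pyrex should give the cyclobutane photoadduct F3. AcOH/THF/H2O removes the primary and secondary silyl groups and keeps the tertiary one, giving the cyclobutane diol F4. 1,1'-Thiocarbonyldiimidazole gives the cyclic thionocarbonate F5. Corey–Winter olefination with P(OMe)3 at 110 °C restores the vinyl group, that is 23, which at this temperature should go on to 24.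

Step 9. What may go wrong: proton removal at C-11 in place of the furan methyl group parks the substrate as an enolate that cannot cyclise, and slow intermolecular Claisen condensation then consumes it. The fallback sets out from acid 11 (through its chloride 13) and comes back at 16. It generates the lateral carbanion regiospecifically by desilylation. 3-Bromofuran is lithiated at C-2 with LDA and alkylated with (trimethylsilyl)methyl trifluoromethanesulfonate to 3-bromo-2-[(trimethylsilyl)methyl]furan F6. As in step 8 this is converted into the zinc chloride F7 and coupled with 13 (Pd(PPh3)4) to the silylmethyl ketone F8. CsF in DMF removes the silyl group, and the dienolate so formed, which can only be the lateral one, closes ring C on the lactone carbonyl to give 16.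

Step 13. What may go wrong: slow initiation on the electron-poor alkyne and the 1,1-disubstituted alkene, so that the catalyst decays before the tetrasubstituted ring alkene is closed. The fallback sets out from silyl ether 17 and comes back at 21, with an olefination in place of the metathesis. Lemieux–Johnson cleavage of the 1,1-disubstituted alkene (OsO4 cat., NaIO4, 2,6-lutidine) gives the C-5 ketone F9. HF·pyridine frees the α-hydroxy ketone F10. DCC esterification with 2-(diethoxyphosphoryl)but-3-enoic acid gives the phosphonate ester F11. Intramolecular Horner–Wadsworth–Emmons olefination with LiCl/i-Pr2NEt, mild enough for the β-acetoxy ketone, closes the butenolide with the vinyl group already on C-4, that is 21.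

**Further compounds**
F1 | step 15 | side-chain diol from 21 (epimers at the new carbinol carbon) | O=C1Cc2occc2C(=O)C[C@@]1(C)[C@H](C)[C@H](OC(C)=O)CC3=C(C(O)CO)C(=O)OC3
F2 | step 15 | tris(triethylsilyl) compound (C-10 enol ether and diol bis-silyl ether) | CC[Si](CC)(CC)OC1=Cc2occc2C(=O)C[C@@]1(C)[C@H](C)[C@H](OC(C)=O)CC3=C(C(CO[Si](CC)(CC)CC)O[Si](CC)(CC)CC)C(=O)OC3
F3 | step 15 | cyclobutane photoadduct with silylated diol side chain on C-4 | CC(=O)O[C@@H]1C[C@@]23COC(=O)[C@]2(C(CO[Si](CC)(CC)CC)O[Si](CC)(CC)CC)[C@H]4c5occc5C(=O)C[C@@](C)([C@@H]1C)[C@@]34O[Si](CC)(CC)CC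
F4 | step 15 | cyclobutane diol with C-10 triethylsilyl ether | CC(=O)O[C@@H]1C[C@@]23COC(=O)[C@]2(C(O)CO)[C@H]4c5occc5C(=O)C[C@@](C)([C@@H]1C)[C@@]34O[Si](CC)(CC)CC
F5 | step 15 | cyclic thionocarbonate of F4 | CC(=O)O[C@@H]1C[C@@]23COC(=O)[C@]2(C6COC(=S)O6)[C@H]4c5occc5C(=O)C[C@@](C)([C@@H]1C)[C@@]34O[Si](CC)(CC)CC
F6 | step 9 | 3-bromo-2-[(trimethylsilyl)methyl]furan | C[Si](C)(C)Cc1occc1Br
F7 | step 9 | chloro{2-[(trimethylsilyl)methyl]furan-3-yl}zinc | C[Si](C)(C)Cc1occc1[Zn]Cl
F8 | step 9 | silylmethyl analogue of ketone 15 | O=C1[C@@](C)(CC(=O)c2ccoc2C[Si](C)(C)C)[C@H](C)[C@@H](CC(=C)CO[Si](c3ccccc3)(c3ccccc3)C(C)(C)C)O1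
F9 | step 13 | C-5 ketone from cleavage of the alkene of 17 | O=C1Cc2occc2C(=O)C[C@@]1(C)[C@H](C)[C@H](OC(C)=O)CC(=O)CO[Si](c3ccccc3)(c3ccccc3)C(C)(C)C
F10 | step 13 | α-hydroxy ketone | O=C1Cc2occc2C(=O)C[C@@]1(C)[C@H](C)[C@H](OC(C)=O)CC(=O)CO
F11 | step 13 | 2-(diethoxyphosphoryl)but-3-enoate ester of F10 | O=C1Cc2occc2C(=O)C[C@@]1(C)[C@H](C)[C@H](OC(C)=O)CC(=O)COC(=O)C(C=C)P(=O)(OCC)OCC
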